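The biaryl bond is not made by coupling two arenes. Instead, ring A of the 6-linked flavone (unit 1) is grown on a carbon already bonded to C8 of the 8-linked flavone (unit 2). Ring A carries oxygen on C5, C7 and C8a, with C6 flanked by C5–O and C7–O. A 3,5-dioxohexanoate chain gives this alternating array when its terminal carbon closes onto the ester. The precursor is therefore a 4-benzyloxy-2-pyranone whose 6-CH2 group sits on C8 of 5,7-di-O-MOM acacetin. One alkoxide treatment opens the lactone and recloses it through carbon. This forms C6–C7, aromatises ring A and leaves only the oxygen para to the biaryl bond (future O1) benzylated.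

Key step: step 7

Assumption: the target SMILES fixes no configuration for the hindered C6–C8'' axis and contains no stereocentre, so the racemic atropisomer mixture is the goal.
Abbreviations in names: Fl8 = 5,7-bis(methoxymethoxy)-2-(4-methoxyphenyl)-4-oxo-4H-chromen-8-yl (unit 2, bonded through C8); MOM = CH2OCH3; Bn = CH2Ph.

Step 1
Reactants: 1 acacetin (5,7-dihydroxy-2-(4-methoxyphenyl)-4H-chromen-4-one)
Product: 2 5,7-bis(methoxymethoxy)-2-(4-methoxyphenyl)-4H-chromen-4-one
Conditions: NaH (3 equiv), MOMCl (3 equiv), DMF, 0 °C to rt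
Reagents that add atoms: chloromethyl methyl ether (MOMCl), COCCl
Why: Williamson-type O-alkylation of the bis-phenoxide, in which full deprotonation by NaH breaks the C5–OH···O=C4 chelate so that both hydroxyls are capped.

Step 2
Reactants: 2 5,7-bis(methoxymethoxy)-2-(4-methoxyphenyl)-4H-chromen-4-one
Product: 3 8-iodo-5,7-bis(methoxymethoxy)-2-(4-methoxyphenyl)-4H-chromen-4-one
Conditions: NIS (1.1 equiv), DMF, rt to 50 °C, dark
Reagents that add atoms: N-iodosuccinimide, O=C1CCC(=O)N1I
Why: Electrophilic aromatic iodination, which in 5,7-dialkoxyflavones lacking a free C5 hydroxyl goes to C8 (C6 is shielded by two acetal groups), under neutral conditions that spare the MOM ethers.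

Step 3
Reactants: 3 8-iodo-5,7-bis(methoxymethoxy)-2-(4-methoxyphenyl)-4H-chromen-4-one; 4 ethyl bromoacetate
Product: 6 ethyl 2-(Fl8)acetate, via zinc reagent BrZnCH2CO2Et 5 (not isolated)
Conditions: 4, Zn dust (TMSCl-activated), THF, 40 °C; then 3, Pd2(dba)3 (2.5 mol %), XPhos (10 mol %), THF, 65 °C
Reagents that add atoms: none
Why: Negishi-type α-arylation of a Reformatsky zinc enolate, in which a bulky biaryl phosphine allows coupling at the di-ortho-substituted C8 and the mild zinc enolate leaves the ring C carbonyl and the acetals alone.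

Step 4
Reactants: 6 ethyl 2-(Fl8)acetate; 7 methyl acetoacetate
Product: 9 methyl 6-(Fl8)-3,5-dioxohexanoate, via dilithio acetoacetate dianion 8 (not isolated)
Conditions: 7 (3 equiv), LiN(i-Pr)2 (6 equiv), THF, −78 to 0 °C; then 6, −78 to 0 °C; sat. aq. NH4Cl
Reagents that add atoms: none
Why: Claisen-type γ-acylation of a β-keto ester dianion, whose terminal carbanion attacks the ester carbonyl one CH2 away from crowded C8, while excess dianion absorbs the acidic protons of the tricarbonyl product and the vinylogous-ester carbonyl of ring C stays inert at low temperature.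

Step 5
Reactants: 9 methyl 6-(Fl8)-3,5-dioxohexanoate
Product: 10 4-hydroxy-6-[(Fl8)methyl]-2H-pyran-2-one
Conditions: DBU (1.5 equiv), toluene, 90 °C; cold aq. citric acid
Reagents that add atoms: none
Why: Base-induced enol lactonisation (intramolecular transesterification) of a 3,5-dioxo ester, the standard entry to 6-substituted 4-hydroxy-2-pyranones, in which the C5 enolate oxygen displaces methoxide from the ester.

Step 6
Reactants: 10 4-hydroxy-6-[(Fl8)methyl]-2H-pyran-2-one
Product: 11 4-benzyloxy-6-[(Fl8)methyl]-2H-pyran-2-one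
Conditions: BnOH, PPh3, DIAD, THF, 0 °C to rt
Reagents that add atoms: benzyl alcohol, OCc1ccccc1
Why: Mitsunobu reaction of the acidic vinylogous-acid hydroxyl, which alkylates O4 under neutral conditions and avoids the C3-alkylation and 2-alkoxy-4-pyranone formation that can accompany halide/base alkylation.

Step 7
Reactants: 11 4-benzyloxy-6-[(Fl8)methyl]-2H-pyran-2-one
Product: 13 8-(4-benzyloxy-2,6-dihydroxyphenyl)-5,7-bis(methoxymethoxy)-2-(4-methoxyphenyl)-4H-chromen-4-one, via benzyl enol ether keto ester 12 (not isolated)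
Conditions: Mg(OBn)2 (4 equiv, from n-Bu2Mg + BnOH), BnOH–THF (1:4), Ar, 65 °C; cold sat. aq. NH4Cl
Reagents that add atoms: none
Why: Benzyloxide adds to the lactone carbonyl of 11 and releases the C6–O enolate, giving keto ester 12 whose (E) double bond, inherited from the ring, keeps the ester and the ketone arm on the same side. Reversible deprotonation of the benzylic CH2 (acidified by the ketone and by ring A of unit 2) lets this carbon attack the ester carbonyl in a 6-(enolendo)-exo-trig Claisen (Dieckmann-type) closure, benzyloxide leaves and the resulting cyclohexenedione tautomerises to the magnesium bis-phenoxide, so that the C6–C7 bond and ring A of unit 1 arise together. The closest known reaction type is the alkoxide-induced opening of 4-alkoxy-6-substituted 2-pyranones with Claisen reclosure to phloroglucinol monoethers, a polyketide-like cyclisation; only the bulk of the aryl group is new. No stereocentre is formed, and because the new ring is symmetric about the biaryl bond no axial isomers exist at this stage. The step needs C-acylation to win over relactonisation and needs the benzyl label to stay on the para oxygen: relactonisation is reversible whereas aromatisation is not, the more acidic C4 carbanion could only make a four-membered ring, and matching the alkoxide to the enol ether makes any addition–elimination at that carbon degenerate. The C5 MOM ether of unit 2 guarantees that a transient base-induced opening of its ring C can only reclose to the 8-substituted flavone.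

Step 8
Reactants: 13 8-(4-benzyloxy-2,6-dihydroxyphenyl)-5,7-bis(methoxymethoxy)-2-(4-methoxyphenyl)-4H-chromen-4-one
Product: 14 8-[4-benzyloxy-2,6-bis(methoxymethoxy)phenyl]-5,7-bis(methoxymethoxy)-2-(4-methoxyphenyl)-4H-chromen-4-one
Conditions: NaH (2.5 equiv), MOMCl (3 equiv), DMF, 0 °C to rt
Reagents that add atoms: chloromethyl methyl ether (MOMCl), COCCl
Why: Williamson-type acetalisation of the two symmetry-equivalent phenoxides, which leaves the benzyl ether as the only differentiated oxygen of the new ring.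

Step 9
Reactants: 14 8-[4-benzyloxy-2,6-bis(methoxymethoxy)phenyl]-5,7-bis(methoxymethoxy)-2-(4-methoxyphenyl)-4H-chromen-4-one
Product: 15 8-[4-hydroxy-2,6-bis(methoxymethoxy)phenyl]-5,7-bis(methoxymethoxy)-2-(4-methoxyphenyl)-4H-chromen-4-one
Conditions: H2 (1 atm), 10% Pd/C, EtOAc–EtOH, rt
Reagents that add atoms: none
Why: Catalytic hydrogenolysis of an aryl benzyl ether, routine on flavones at atmospheric pressure and stopped after one equivalent of hydrogen so that the conjugated C2=C3 bond, the acetals and the methyl ether remain.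

Step 10
Reactants: 15 8-[4-hydroxy-2,6-bis(methoxymethoxy)phenyl]-5,7-bis(methoxymethoxy)-2-(4-methoxyphenyl)-4H-chromen-4-one; 16 methyl 3-(4-methoxyphenyl)prop-2-ynoate
Product: 17 methyl (Z)-3-[4-(Fl8)-3,5-bis(methoxymethoxy)phenoxy]-3-(4-methoxyphenyl)prop-2-enoate
Conditions: K2CO3 (1.5 equiv), DMF, 90 °C
Reagents that add atoms: none
Why: Base-mediated oxa-Michael addition of the unhindered phenoxide to the β-carbon of the aryl propiolate, where anti addition should favour the Z enol ether drawn and the geometry is immaterial because it equilibrates under the acid of the closing step.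

Step 11
Reactants: 17 methyl (Z)-3-[4-(Fl8)-3,5-bis(methoxymethoxy)phenoxy]-3-(4-methoxyphenyl)prop-2-enoate
Product: 18 (Z)-3-[4-(Fl8)-3,5-bis(methoxymethoxy)phenoxy]-3-(4-methoxyphenyl)prop-2-enoic acid
Conditions: LiOH·H2O (3 equiv), THF–MeOH–H2O, 40 °C; cold 1 M HCl to pH 4
Reagents that add atoms: lithium hydroxide, [Li+].[OH-]
Why: Ester saponification by acyl–oxygen cleavage under mild conditions that the aryl enol ether, the acetals and ring C of unit 2 tolerate.

Step 12
Reactants: 18 (Z)-3-[4-(Fl8)-3,5-bis(methoxymethoxy)phenoxy]-3-(4-methoxyphenyl)prop-2-enoic acid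
Product: 21 6-[5,7-dihydroxy-2-(4-methoxyphenyl)-4-oxo-4H-chromen-8-yl]-5,7-dihydroxy-2-(4-methoxyphenyl)-4H-chromen-4-one (racemic), via mixed trifluoroacetic anhydride 19 (not isolated), via tetra-MOM biflavone 20 (not isolated)
Conditions: (CF3CO)2O (1.5 equiv), CH2Cl2, 0 °C to rt; evaporate; then 3 M HCl, MeOH–THF, 50 °C
Reagents that add atoms: none
Why: Intramolecular Friedel–Crafts acylation by the mixed anhydride (as in closures of electron-rich 2-aryloxybenzoic acids to xanthones) at a position activated by three oxygens and identical to its twin by symmetry, so only the 6-linked flavone can form and the axis arises as a racemate, while deferring acetal cleavage to a methanolic stage lets MeOH trap the formaldehyde units instead of the phenolic rings.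

Compound list
1 | acacetin, 5,7-dihydroxy-2-(4-methoxyphenyl)-4H-chromen-4-one | COc1ccc(-c2cc(=O)c3c(O)cc(O)cc3o2)cc1 | starting material
2 | 5,7-bis(methoxymethoxy)-2-(4-methoxyphenyl)-4H-chromen-4-one | COCOc1cc(OCOC)c2c(=O)cc(-c3ccc(OC)cc3)oc2c1 | intermediate
3 | 8-iodo-5,7-bis(methoxymethoxy)-2-(4-methoxyphenyl)-4H-chromen-4-one | COCOc1cc(OCOC)c2c(=O)cc(-c3ccc(OC)cc3)oc2c1I | intermediate
4 | ethyl bromoacetate | CCOC(=O)CBr | starting material
5 | (2-ethoxy-2-oxoethyl)zinc bromide | CCOC(=O)C[Zn]Br | intermediate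
6 | ethyl 2-[5,7-bis(methoxymethoxy)-2-(4-methoxyphenyl)-4-oxo-4H-chromen-8-yl]acetate | CCOC(=O)Cc1c(OCOC)cc(OCOC)c2c(=O)cc(-c3ccc(OC)cc3)oc12 | intermediate
7 | methyl acetoacetate | COC(=O)CC(C)=O | starting material
8 | dilithium dianion of methyl acetoacetate | [Li+].[Li+].COC(=O)[CH-]C(=O)[CH2-] | intermediate
9 | methyl 6-[5,7-bis(methoxymethoxy)-2-(4-methoxyphenyl)-4-oxo-4H-chromen-8-yl]-3,5-dioxohexanoate | COC(=O)CC(=O)CC(=O)Cc1c(OCOC)cc(OCOC)c2c(=O)cc(-c3ccc(OC)cc3)oc12 | intermediate
10 | 4-hydroxy-6-{[5,7-bis(methoxymethoxy)-2-(4-methoxyphenyl)-4-oxo-4H-chromen-8-yl]methyl}-2H-pyran-2-one | O=c1cc(O)cc(Cc2c(OCOC)cc(OCOC)c3c(=O)cc(-c4ccc(OC)cc4)oc23)o1 | intermediate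
11 | 4-benzyloxy-6-{[5,7-bis(methoxymethoxy)-2-(4-methoxyphenyl)-4-oxo-4H-chromen-8-yl]methyl}-2H-pyran-2-one | O=c1cc(OCc2ccccc2)cc(Cc2c(OCOC)cc(OCOC)c3c(=O)cc(-c4ccc(OC)cc4)oc23)o1 | intermediate
12 | benzyl (E)-3-benzyloxy-6-[5,7-bis(methoxymethoxy)-2-(4-methoxyphenyl)-4-oxo-4H-chromen-8-yl]-5-oxohex-2-enoate | O=C(OCc1ccccc1)/C=C(/OCc1ccccc1)CC(=O)Cc1c(OCOC)cc(OCOC)c2c(=O)cc(-c3ccc(OC)cc3)oc12 | intermediate
13 | 8-(4-benzyloxy-2,6-dihydroxyphenyl)-5,7-bis(methoxymethoxy)-2-(4-methoxyphenyl)-4H-chromen-4-one | Oc1cc(OCc2ccccc2)cc(O)c1-c1c(OCOC)cc(OCOC)c2c(=O)cc(-c3ccc(OC)cc3)oc12 | intermediate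
14 | 8-[4-benzyloxy-2,6-bis(methoxymethoxy)phenyl]-5,7-bis(methoxymethoxy)-2-(4-methoxyphenyl)-4H-chromen-4-one | COCOc1cc(OCc2ccccc2)cc(OCOC)c1-c1c(OCOC)cc(OCOC)c2c(=O)cc(-c3ccc(OC)cc3)oc12 | intermediate
15 | 8-[4-hydroxy-2,6-bis(methoxymethoxy)phenyl]-5,7-bis(methoxymethoxy)-2-(4-methoxyphenyl)-4H-chromen-4-one | COCOc1cc(O)cc(OCOC)c1-c1c(OCOC)cc(OCOC)c2c(=O)cc(-c3ccc(OC)cc3)oc12 | intermediate
16 | methyl 3-(4-methoxyphenyl)prop-2-ynoate | COC(=O)C#Cc1ccc(OC)cc1 | starting material
17 | methyl (Z)-3-{4-[5,7-bis(methoxymethoxy)-2-(4-methoxyphenyl)-4-oxo-4H-chromen-8-yl]-3,5-bis(methoxymethoxy)phenoxy}-3-(4-methoxyphenyl)prop-2-enoate | COC(=O)/C=C(\Oc1cc(OCOC)c(-c2c(OCOC)cc(OCOC)c3c(=O)cc(-c4ccc(OC)cc4)oc23)c(OCOC)c1)c1ccc(OC)cc1 | intermediate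
18 | (Z)-3-{4-[5,7-bis(methoxymethoxy)-2-(4-methoxyphenyl)-4-oxo-4H-chromen-8-yl]-3,5-bis(methoxymethoxy)phenoxy}-3-(4-methoxyphenyl)prop-2-enoic acid | OC(=O)/C=C(\Oc1cc(OCOC)c(-c2c(OCOC)cc(OCOC)c3c(=O)cc(-c4ccc(OC)cc4)oc23)c(OCOC)c1)c1ccc(OC)cc1 | intermediate
19 | mixed anhydride of acid 18 and trifluoroacetic acid | O=C(OC(=O)C(F)(F)F)/C=C(\Oc1cc(OCOC)c(-c2c(OCOC)cc(OCOC)c3c(=O)cc(-c4ccc(OC)cc4)oc23)c(OCOC)c1)c1ccc(OC)cc1 | intermediate
20 | 6-[5,7-bis(methoxymethoxy)-2-(4-methoxyphenyl)-4-oxo-4H-chromen-8-yl]-5,7-bis(methoxymethoxy)-2-(4-methoxyphenyl)-4H-chromen-4-one | COc1ccc(-c2cc(=O)c3c(OCOC)c(-c4c(OCOC)cc(OCOC)c5c(=O)cc(-c6ccc(OC)cc6)oc45)c(OCOC)cc3o2)cc1 | intermediate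
21 | 6-[5,7-dihydroxy-2-(4-methoxyphenyl)-4-oxo-4H-chromen-8-yl]-5,7-dihydroxy-2-(4-methoxyphenyl)-4H-chromen-4-one (4',4'''-di-O-methyl-6,8''-biapigenin, racemic axis) | COc1ccc(-c2cc(=O)c3c(O)c(-c4c(O)cc(O)c5c(=O)cc(-c6ccc(OC)cc6)oc45)c(O)cc3o2)cc1 | target

Total step count: 12. Longest linear sequence: 12 steps (1 to 21).

Steps most likely to fail

**Step 7.**
- What may go wrong: the crowded benzylic carbanion may reach the ester too slowly. The opened chain then keeps relactonising, or it is cut by retro-Claisen attack of alkoxide on the ketone.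
- Fallback: ring construction is given up and the biaryl bond is made by Suzuki–Miyaura coupling. This sets out from 3 and comes back to the route at 14.
- Phloroglucinol is mono-O-benzylated (BnBr, K2CO3, DMF, excess triol) to 5-benzyloxyresorcinol F1.
- Both hydroxyls are capped (NaH, MOMCl, DMF) to give 1-benzyloxy-3,5-bis(methoxymethoxy)benzene F2.
- Directed ortho-lithiation between the two acetal oxygens (n-BuLi, THF, 0 °C) and quenching with 2-isopropoxy-4,4,5,5-tetramethyl-1,3,2-dioxaborolane give the pinacol boronate F3.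
- Coupling of F3 with 3 (Pd(OAc)2, SPhos, K3PO4, toluene–H2O, 100 °C) delivers 14.

**Step 4.**
- What may go wrong: proton transfer from the acidic arylacetate CH2 to the strongly basic dianion, or competing attack on ring C, may stall the acylation.
- Fallback: a far less basic dienolate and a thermal acylketene closure are used. This sets out from 6 and comes back at 10.
- Compound 6 is saponified (LiOH, THF–H2O) to 2-(Fl8)acetic acid F4.
- F4 is activated with 1,1'-carbonyldiimidazole to the acyl imidazole F5.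
- F5 acylates the lithium dienolate of 2,2,6-trimethyl-4H-1,3-dioxin-4-one (LiN(SiMe3)2, THF, −78 °C) to give the keto-dioxinone F6.
- Heating in toluene at 110 °C expels acetone. The acylketene F7 is trapped by its own enolised ketone to give 10.

**Step 12.**
- What may go wrong: early loss of acetals in the acidic acylation medium, with the released formaldehyde units captured by the electron-rich rings.
- Intermolecular trifluoroacetylation of the arene, or sluggish attack by the stabilised acyl cation, may also erode the closure.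
- Fallback: ring C is built under neutral to basic palladium catalysis. This sets out from 15 and comes back at 20.
- Mono-iodination ortho to the free hydroxyl (NIS, 1 equiv, MeCN, −20 °C) gives the iodophenol F8.
- Carbonylative Sonogashira coupling with 4-ethynylanisole (CO, PdCl2(dppf), Et2NH, 80 °C) gives the o-hydroxyaryl ynone F9.
- F9 closes in the same pot by amine-mediated 6-endo-dig conjugate addition to 20. The HCl–MeOH stage of step 12 then gives 21.

Further compounds
F1 | step 7 | 5-benzyloxybenzene-1,3-diol | Oc1cc(O)cc(OCc2ccccc2)c1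
F2 | step 7 | 1-benzyloxy-3,5-bis(methoxymethoxy)benzene | COCOc1cc(OCOC)cc(OCc2ccccc2)c1
F3 | step 7 | 2-[4-benzyloxy-2,6-bis(methoxymethoxy)phenyl]-4,4,5,5-tetramethyl-1,3,2-dioxaborolane | COCOc1cc(OCc2ccccc2)cc(OCOC)c1B1OC(C)(C)C(C)(C)O1
F4 | step 4 | 2-[5,7-bis(methoxymethoxy)-2-(4-methoxyphenyl)-4-oxo-4H-chromen-8-yl]acetic acid | OC(=O)Cc1c(OCOC)cc(OCOC)c2c(=O)cc(-c3ccc(OC)cc3)oc12
F5 | step 4 | 1-{2-[5,7-bis(methoxymethoxy)-2-(4-methoxyphenyl)-4-oxo-4H-chromen-8-yl]acetyl}imidazole | O=C(Cc1c(OCOC)cc(OCOC)c2c(=O)cc(-c3ccc(OC)cc3)oc12)n1ccnc1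
F6 | step 4 | 6-{3-[5,7-bis(methoxymethoxy)-2-(4-methoxyphenyl)-4-oxo-4H-chromen-8-yl]-2-oxopropyl}-2,2-dimethyl-4H-1,3-dioxin-4-one | CC1(C)OC(CC(=O)Cc2c(OCOC)cc(OCOC)c3c(=O)cc(-c4ccc(OC)cc4)oc23)=CC(=O)O1
F7 | step 4 | 6-[5,7-bis(methoxymethoxy)-2-(4-methoxyphenyl)-4-oxo-4H-chromen-8-yl]-3,5-dioxohex-1-en-1-one (acylketene) | O=C=CC(=O)CC(=O)Cc1c(OCOC)cc(OCOC)c2c(=O)cc(-c3ccc(OC)cc3)oc12
F8 | step 12 | 8-[4-hydroxy-3-iodo-2,6-bis(methoxymethoxy)phenyl]-5,7-bis(methoxymethoxy)-2-(4-methoxyphenyl)-4H-chromen-4-one | COCOc1cc(O)c(I)c(OCOC)c1-c1c(OCOC)cc(OCOC)c2c(=O)cc(-c3ccc(OC)cc3)oc12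
F9 | step 12 | 8-{4-hydroxy-3-[3-(4-methoxyphenyl)prop-2-ynoyl]-2,6-bis(methoxymethoxy)phenyl}-5,7-bis(methoxymethoxy)-2-(4-methoxyphenyl)-4H-chromen-4-one | COCOc1cc(O)c(C(=O)C#Cc2ccc(OC)cc2)c(OCOC)c1-c1c(OCOC)cc(OCOC)c2c(=O)cc(-c3ccc(OC)cc3)oc12
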